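At 80.0 min I read the south run, charged with the most free catalyst of the three, and over its last stretch, from 40.0 min, its readings give product at 0.480 /min. This reading is my quantity, the turnover of second catalyst (the field's turnover frequency): product made per minute per second catalyst charged, with reagent near its charge. The south-east run gives 0.425 /min on less free catalyst, a small step down, and I take the south figure as the top rate.

| flask | substrate | reagent | free catalyst | second catalyst | remark |
|---|---|---|---|---|---|
| south-east | 0.10 M | 0.10 M | 0.70 mM | 0.50 mM | run made earlier |
| south | 0.10 M | 0.10 M | 1.1 mM | 0.50 mM | run made earlier |
| east | 0.10 M | 0.10 M | 0.50 mM | 1 mM | run made earlier |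
| flask | 0.10 M | 0.100 M | 0.50 mM | 0.50 mM |  |

| run | time / min | product / % | substrate / % |
|---|---|---|---|
| south-east | 8.00 | 0 | 95.6 |
| south-east | 20.0 | 1.5 | 89.9 |
| south-east | 40.0 | 6.8 | 86.1 |
| south-east | 60.0 | 9.2 | 79.7 |
| south-east | 80.0 | 15.3 | 75.2 |
| south | 6.00 | 0.6 | 93.9 |
| south | 12.0 | 1.7 | 90.5 |
| south | 25.0 | 5.0 | 83.7 |
| south | 40.0 | 5.3 | 77.9 |
| south | 80.0 | 14.9 | 69.6 |
| east | 15.0 | 2.2 | 97.9 |
| east | 30.0 | 6.8 | 89.3 |
| east | 50.0 | 10.1 | 85.6 |
| east | 60.0 | 14.0 | 84.3 |
| east | 80.0 | 15.6 | 81.9 |

(standard deviation of a reading: 1 percentage point)

* apparent order in reagent when 30% of the substrate are converted (percent change of the rate of making product for one percent more reagent charged)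
* factor on the rate of making product when 30% of the substrate are converted if reagent is charged twice over

- "the catalyst" is free catalyst with its forms; second catalyst is a second catalyst
- no earlier run changes the charge of reagent; that part of a forecast is a guess

The flask has the free catalyst of the east run, so I draw its curve from there, with a cap of its own:

cap = turnover × second catalyst = 0.240 mM/min

Substrate in the east run starts down at 0.357 mM/min, faster than the cap, so I expect an intermediate to pile up in the flask and product to trail. Later the east substrate falls at 0.123 mM/min, below the cap. I take that crossing as the knee of the flask's curve. For a rate of supply × cap/(supply + cap), with the cap in proportion to reagent, the order in reagent is the rate over the cap. The east run makes product at 0.176 mM/min, which I put in as the flask's rate, and I go round twice: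

first share of the cap = 0.733

second share, with the late supply = 0.514

My own judgement is to take the order near that second share, and the same formula gives a factor of 1.35 for reagent charged twice over. The east run ends with 81.9% of its substrate left, more than the 70.0% left at the conversion asked, so my reckoning comes from an earlier stage than the one asked.

The forecast says 0.4 and 1.35, adding “No run varies reagent, so its role is a guess”.

The flask gives an order of 0.59, above both estimates, and a factor of 1.26, below mine.

    free catalyst → spent catalyst (k = 0.540 /h)
    second catalyst + open intermediate ⇌ catalyst intermediate (K = 870 /M, k = 14000 /M/h)
    reagent + catalyst intermediate → second catalyst + product (k = 340 /M/h)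
    substrate + free catalyst ⇌ free catalyst + open intermediate (K = 0.610, k = 450 /M/h)

At 80.0 min the binding of open intermediate to second catalyst relaxes with a half-life of 0.422 min, far shorter than the 144 min of the step that makes open intermediate, and catalyst intermediate stands at 63.4% of the second catalyst charged. The flask's turnover from 40.0 min to 80.0 min is 0.329 /min, against the 0.480 /min read in the south run, a share of 0.685. Twice the free catalyst multiplies the flask's rate by 7.93.

(All runs stem from a simulated flask with constants of no real substance; the scatter is artificial.)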